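# Proposed synthesis of CNP0169028.1 by enzymatic dearomatisation of bromobenzene

Numbering used throughout: ring carbons C1–C6, with C1 bearing the exocyclic C7H2–OBz, C2 the vinylic CH, C3 (OAc), C4 (OH), C5 (OBz), C6 (OH); O3–O7 are the oxygens on C3–C7.

## Analysis of the target

Target 11 is a carbasugar-type cyclohexene: one carbocycle C1–C6, a trisubstituted C1=C2 alkene, the exocyclic C7 on C1, and an oxygen on every other ring carbon. The four contiguous stereocenters are C3 (R), C4 (S), C5 (R) and C6 (S), with O3/O4 trans, O4/O5 cis and O5/O6 trans. This trans–cis–trans (galacto-type) tetrad would be meso without C7 and the acyl pattern, so the handedness lies only in which end carries C7 and which oxygens are acylated. The feature the route is built on is the cis-diol C4–C5 inside a six-membered all-carbon ring with unsaturation at C1=C2: ring C1–C6 is a benzene ring whose C4–C5 edge has been cis-dihydroxylated, and C3 and C6 are the termini of the remaining diene. O4 and O6 are in addition 1,3-anti, which allows C6 to be set from O4. The sensitive groups are three esters of two kinds beside two free secondary hydroxyls: the O5 benzoate sits between O4–H (cis) and O6–H (trans), and the O3 acetate is next to O4–H, so any basic step after the hydroxyls are free invites acyl migration. Every intermediate with C6 at the ketone level can aromatise by losing two oxygen substituents. The difficulty is therefore not the seven-carbon skeleton but telling five oxygens apart (one acetate, two benzoates, two free) while four stereocenters are set.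

## Retrosynthetic reasoning

**11 to 10 (C6–H bond).** The last bond made is C6–H, by reduction of the C6 ketone of 10. Hydride must arrive on the face of C6 on which O4 stands; intramolecular delivery from the free O4–H gives the O4/O6 anti and O5/O6 trans relation. This is done last and under acidic conditions, so the free O4–H and O6–H never meet base while they flank the O5 benzoate. The ketone at C6 is not a detour: it makes C1 nucleophilic for the next cut, and it is what the bromine of 1 becomes.

**10 to 7 via 9 and 8 (C1–C7 bond).** With C6 as a ketone, C1 is the α-carbon of an enone, so C7 can be added as a one-carbon electrophile by Morita–Baylis–Hillman hydroxymethylation of 7 to 8. O7 is then the only free hydroxyl and is benzoylated (9) before the silyl ether on O4 is removed (10). O7 must be acylated before the reduction, because a free O7–H is also β to the ketone and could deliver hydride to either face.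

**7 to 4 via 6 and 5 (C3–O3 and C6=O).** Both oxygens come from one photooxygenation: a [4+2] addition across C3 and C6 of diene 4, anti to the substituents on C4 and C5, which fixes C3. Reduction of peroxide 5 leaves a bromohydrin at C6 that collapses to the ketone, so the bromine decides which terminus becomes the carbonyl. Alcohol 6 is acetylated to 7, placing the acetate of the target as soon as O3 exists.

**4 to 2 via 3 (O4 versus O5).** The two hydroxyls of 2 differ only in their neighbour: O5 is next to the bromine-bearing carbon, O4 next to a CH=. A bulky silyl group goes to O4 (3) and the benzoate of the target to O5 (4). A cyclic ketal across O4/O5 was avoided on purpose, since it would postpone this differentiation to a stage where nothing distinguishes the two oxygens as clearly.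

**2 to 1 (the ring and the C4/C5 cis-diol).** All six ring carbons and the two stereocenters C4 and C5 come from enzymatic cis-dihydroxylation of the flat, achiral arene 1. The product 2 carries a diene poised for the [4+2] and a bromine that later tells O4 from O5 and marks C6 as the carbonyl carbon. C3 and C6 are then relayed from C4/C5 by substrate control.

## Alternatives that were turned down

Alternative 1: the textbook route cuts the C1=C2 double bond by ring-closing metathesis of the acyclic octa-1,7-diene A2. Its four stereocenters are bought with D-galactose A1, whose C2–C5 have the threo–erythro–threo pattern of C3–C6 of 11. The forward key step is metathesis of A2, closing the ring at C1=C2. It was turned down because that step forms one C=C bond and no stereocenter, while everything difficult moves into making A2. A1 must be opened, one terminus made into a vinyl group and the other into a 1,1-disubstituted alkene carrying C7, and five oxygens must carry several different groups on an open chain where acyl and silyl groups migrate easily. A count of the operations comes to well over twelve steps before the ring exists, and the metathesis must form a trisubstituted alkene between two oxygenated allylic centers, which is the slow case.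

Alternative 2: the ring is bought as (−)-shikimic acid A3, which holds C1–C7 and O3, O4 and O5. The disconnection is the C6–O6 bond; the forward key step is allylic hydroxylation at C6 of a protected methyl 4-epi-shikimate A4, trans to O5, followed by ester reduction. It was turned down because A3 has the wrong configuration at C4 (11 is a 4-epi-shikimate), so the central carbinol of a triol must first be inverted. The C6 methylene is allylic to an electron-poor, ester-conjugated alkene, and nothing in A4 controls the face or even the site of oxidation (C3–H competes). The chiral pool thus supplies two of four stereocenters correctly, and the other two cost more steps than the whole route below.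

Alternative 3: the bonds C3–C4 and C5–C6 are cut by a Diels–Alder reaction of the 1,4-diacetoxy diene A5 with vinylene carbonate A6 to give cycloadduct A7. The forward key step is a thermal [4+2] that closes the ring and sets all four stereocenters at once; the exo mode is needed for O3/O4 and O5/O6 to be trans. It was turned down because an electron-rich diene and a weakly activated dienophile need forcing conditions, under which the endo (all-cis) adduct is normally preferred. No chiral catalyst has a handle on this pair, so A7 would be racemic. A7 also carries its oxygens in equivalent pairs (two acetates, one carbonate), so the real problem of 11, telling O3 from O6 and O4 from O5, would begin only after the key step.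

Key step: step 1

## Route

Remark: the recombinant whole-cell catalyst for arene cis-dihydroxylation is treated as an accessible reagent; its product 2 is also an article of commerce, so the route does not depend on fermentation capacity.

Step 1
Reactants: 1 bromobenzene
Product: 2 (1S,2S)-3-bromocyclohexa-3,5-diene-1,2-diol
Conditions: E. coli JM109 (pDTG601) whole cells expressing toluene dioxygenase, IPTG-induced, glucose-fed, air/O2, pH 7, 35 °C; EtOAc extraction, crystallisation
Reagents that add atoms: dioxygen, O=O
Why: This is arene cis-dihydroxylation by a Rieske non-heme iron dioxygenase (toluene dioxygenase class), and the closest known reaction type is the same oxidation of other monohalobenzenes. Electrons from NADH pass through the reductase, the ferredoxin and the Rieske [2Fe–2S] cluster to the mononuclear iron site, where bound dioxygen is delivered suprafacially as two C–O bonds to the C2–C3 edge of 1 (ortho and meta to bromine), so the two hydroxyls are cis by mechanism. No ring is closed; the step turns the planar arene into ring C1–C6 of the target at the oxidation level of a diene diol. Both new stereocenters (C4 and C5 of 11) are set by the active site, which holds the bromine in one pocket and so selects one of the two enantiotopic ortho/meta edges and one face, giving the (1S,2S) diol. The step needs edge selectivity (2,3 and not 3,4), enantioselectivity and a stop at the diol stage; the enzyme supplies the first two, and the host supplies the third because it lacks the diol dehydrogenase that would rearomatise 2 to a catechol. The bromine that steers the enzyme is kept on purpose, since it later tells O4 from O5 (step 2) and marks C6 as the carbonyl carbon (step 4). The diol should be kept cold and at pH 7 or above, because acid dehydrates it to bromophenols.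

Step 2
Reactants: 2 (1S,2S)-3-bromocyclohexa-3,5-diene-1,2-diol
Product: 3 (1S,6S)-2-bromo-6-[(tert-butyldimethylsilyl)oxy]cyclohexa-2,4-dien-1-ol
Conditions: TBSCl (1.05 equiv), imidazole, DMF, −20 °C
Reagents that add atoms: tert-butyldimethylsilyl chloride, CC(C)(C)[Si](C)(C)Cl
Why: This is regioselective silylation of the less hindered hydroxyl of a diol: the hydroxyl next to the bromine-bearing sp2 carbon (later O5) is shielded by the bromine, while the one next to CH= (later O4) should react first with a bulky silyl chloride at low temperature. No stereocenter is touched.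

Step 3
Reactants: 3 (1S,6S)-2-bromo-6-[(tert-butyldimethylsilyl)oxy]cyclohexa-2,4-dien-1-ol
Product: 4 (1S,6S)-2-bromo-6-[(tert-butyldimethylsilyl)oxy]cyclohexa-2,4-dien-1-yl benzoate
Conditions: BzCl, pyridine, DMAP (cat.), CH2Cl2, 0 °C
Reagents that add atoms: benzoyl chloride, O=C(Cl)c1ccccc1
Why: This is a DMAP-catalysed acylation of the remaining hindered allylic hydroxyl, and the benzoate placed here is the C5 benzoate of the target. It is run cold and buffered because dienyl esters aromatise by loss of benzoic acid under acid or heat, and 4 is used without storage.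

Step 4
Reactants: 4 (1S,6S)-2-bromo-6-[(tert-butyldimethylsilyl)oxy]cyclohexa-2,4-dien-1-yl benzoate
Product: 6 (1S,5R,6S)-6-[(tert-butyldimethylsilyl)oxy]-5-hydroxy-2-oxocyclohex-3-en-1-yl benzoate, via bromo endoperoxide 5 (not isolated)
Conditions: O2, tetraphenylporphyrin (cat.), visible light, CH2Cl2, −78 °C; then thiourea (2.2 equiv), MeOH, −78 °C to 0 °C
Reagents that add atoms: dioxygen, O=O
Why: Singlet dioxygen adds [4+2] to the cyclic s-cis diene from the face anti to the two cis oxygen substituents to give 5, and this anti attack sets C3 (R) by substrate control from C4/C5. Thiourea reduces the O–O bond and the bromohydrin at C6 loses HBr at once, so the carbonyl can appear only at the bromine-bearing carbon; the sequence is known for the corresponding halodiene ketals. The amidine formed from thiourea should take up the HBr and spare the silyl ether.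

Step 5
Reactants: 6 (1S,5R,6S)-6-[(tert-butyldimethylsilyl)oxy]-5-hydroxy-2-oxocyclohex-3-en-1-yl benzoate
Product: 7 (1S,5R,6S)-5-(acetyloxy)-6-[(tert-butyldimethylsilyl)oxy]-2-oxocyclohex-3-en-1-yl benzoate
Conditions: Ac2O, pyridine, DMAP (cat.), CH2Cl2, 0 °C
Reagents that add atoms: acetic anhydride, CC(=O)OC(C)=O
Why: This acetylates the only free hydroxyl, which places the C3 acetate of the target and blocks O3 before the hydroxymethylation. A short reaction at 0 °C should avoid enolisation toward C5.

Step 6
Reactants: 7 (1S,5R,6S)-5-(acetyloxy)-6-[(tert-butyldimethylsilyl)oxy]-2-oxocyclohex-3-en-1-yl benzoate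
Product: 8 (1S,5R,6S)-5-(acetyloxy)-6-[(tert-butyldimethylsilyl)oxy]-3-(hydroxymethyl)-2-oxocyclohex-3-en-1-yl benzoate
Conditions: 37% aq. HCHO, imidazole (1 equiv), THF/1 M aq. NaHCO3, rt
Reagents that add atoms: formaldehyde, C=O
Why: This is a Morita–Baylis–Hillman α-hydroxymethylation: imidazole adds reversibly to C2 of the enone, the enolate is trapped at C1 by formaldehyde and the catalyst is expelled, which forms the C1–C7 bond at the only α-position available. The reaction type is established for silyl- and ketal-protected 4-oxygenated cyclohex-2-enones, and the weakly basic medium is chosen to spare the esters and the C5 stereocenter; no new stereocenter is formed.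

Step 7
Reactants: 8 (1S,5R,6S)-5-(acetyloxy)-6-[(tert-butyldimethylsilyl)oxy]-3-(hydroxymethyl)-2-oxocyclohex-3-en-1-yl benzoate
Product: 9 [(3R,4S,5S)-3-(acetyloxy)-5-(benzoyloxy)-4-[(tert-butyldimethylsilyl)oxy]-6-oxocyclohex-1-en-1-yl]methyl benzoate
Conditions: BzCl, pyridine, CH2Cl2, −20 °C to 0 °C
Reagents that add atoms: benzoyl chloride, O=C(Cl)c1ccccc1
Why: This acylates the only free (primary allylic) hydroxyl; DMAP is left out because the product is a Morita–Baylis–Hillman-type allylic ester that strongly nucleophilic amines could displace in an SN2′ manner. O7 is capped now so that it cannot direct hydride in step 9.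

Step 8
Reactants: 9 [(3R,4S,5S)-3-(acetyloxy)-5-(benzoyloxy)-4-[(tert-butyldimethylsilyl)oxy]-6-oxocyclohex-1-en-1-yl]methyl benzoate
Product: 10 [(3R,4S,5S)-3-(acetyloxy)-5-(benzoyloxy)-4-hydroxy-6-oxocyclohex-1-en-1-yl]methyl benzoate
Conditions: HF·pyridine, pyridine/THF, 0 °C to rt
Reagents that add atoms: none
Why: This is fluoride cleavage of the secondary silyl ether under buffered, weakly acidic conditions, where neither the cis O5-to-O4 benzoyl shift nor β-elimination of the β-hydroxy ketone should be fast. It frees O4–H, the directing group for the last step.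

Step 9
Reactants: 10 [(3R,4S,5S)-3-(acetyloxy)-5-(benzoyloxy)-4-hydroxy-6-oxocyclohex-1-en-1-yl]methyl benzoate
Product: 11 [(3R,4S,5R,6S)-3-(acetyloxy)-5-(benzoyloxy)-4,6-dihydroxycyclohex-1-en-1-yl]methyl benzoate
Conditions: Me4NBH(OAc)3, MeCN/AcOH (1:1), −30 °C
Reagents that add atoms: none
Why: This is an Evans–Saksena hydroxyl-directed reduction: O4–H exchanges an acetate on boron and the alkoxyborohydride delivers hydride through a six-membered transition state to the face of C6=O on which O4 stands, giving the 1,3-anti diol, that is O6 trans to O5 (C6 S). The reagent is too weak to reduce the enone intermolecularly at this temperature, so directed 1,2-reduction is expected, and the acetic acid medium should suppress acyl migration in the product.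

## Compound list

1 | bromobenzene | Brc1ccccc1 | starting material
2 | (1S,2S)-3-bromocyclohexa-3,5-diene-1,2-diol | O[C@H]1C=CC=C(Br)[C@H]1O | intermediate
3 | (1S,6S)-2-bromo-6-[(tert-butyldimethylsilyl)oxy]cyclohexa-2,4-dien-1-ol | CC(C)(C)[Si](C)(C)O[C@H]1C=CC=C(Br)[C@H]1O | intermediate
4 | (1S,6S)-2-bromo-6-[(tert-butyldimethylsilyl)oxy]cyclohexa-2,4-dien-1-yl benzoate | CC(C)(C)[Si](C)(C)O[C@H]1C=CC=C(Br)[C@H]1OC(=O)c1ccccc1 | intermediate
5 | (1R,4R,7S,8R)-1-bromo-8-[(tert-butyldimethylsilyl)oxy]-2,3-dioxabicyclo[2.2.2]oct-5-en-7-yl benzoate (peroxide bridge anti to both oxygen substituents) | CC(C)(C)[Si](C)(C)O[C@H]1[C@H]2C=C[C@](Br)(OO2)[C@H]1OC(=O)c1ccccc1 | intermediate (not isolated)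
6 | (1S,5R,6S)-6-[(tert-butyldimethylsilyl)oxy]-5-hydroxy-2-oxocyclohex-3-en-1-yl benzoate | CC(C)(C)[Si](C)(C)O[C@H]1[C@H](O)C=CC(=O)[C@H]1OC(=O)c1ccccc1 | intermediate
7 | (1S,5R,6S)-5-(acetyloxy)-6-[(tert-butyldimethylsilyl)oxy]-2-oxocyclohex-3-en-1-yl benzoate | CC(C)(C)[Si](C)(C)O[C@H]1[C@H](OC(C)=O)C=CC(=O)[C@H]1OC(=O)c1ccccc1 | intermediate
8 | (1S,5R,6S)-5-(acetyloxy)-6-[(tert-butyldimethylsilyl)oxy]-3-(hydroxymethyl)-2-oxocyclohex-3-en-1-yl benzoate | CC(C)(C)[Si](C)(C)O[C@H]1[C@H](OC(C)=O)C=C(CO)C(=O)[C@H]1OC(=O)c1ccccc1 | intermediate
9 | [(3R,4S,5S)-3-(acetyloxy)-5-(benzoyloxy)-4-[(tert-butyldimethylsilyl)oxy]-6-oxocyclohex-1-en-1-yl]methyl benzoate | CC(C)(C)[Si](C)(C)O[C@H]1[C@H](OC(C)=O)C=C(COC(=O)c2ccccc2)C(=O)[C@H]1OC(=O)c1ccccc1 | intermediate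
10 | [(3R,4S,5S)-3-(acetyloxy)-5-(benzoyloxy)-4-hydroxy-6-oxocyclohex-1-en-1-yl]methyl benzoate | O[C@H]1[C@H](OC(C)=O)C=C(COC(=O)c2ccccc2)C(=O)[C@H]1OC(=O)c1ccccc1 | intermediate
11 | [(3R,4S,5R,6S)-3-(acetyloxy)-5-(benzoyloxy)-4,6-dihydroxycyclohex-1-en-1-yl]methyl benzoate | CC(=O)O[C@@H]1C=C(COC(=O)c2ccccc2)[C@H](O)[C@@H](OC(=O)c2ccccc2)[C@H]1O | target

## Step count and least certain steps

Total step count: 9. Longest linear sequence: 9 steps (1 to 11).

**Step 1 (key step).** The substrate is volatile and toxic to the cells, so the titre may stay low, and the diol may dehydrate to bromophenols during isolation if the broth turns acidic. The fallback is a non-enzymatic, catalytic desymmetrisation of a meso endoperoxide. It cannot set out from 1, which has no use without the enzyme; it replaces 1 by commercial cyclohexa-1,4-diene F1 and comes back to the route at compound 10.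
- F1 is mono-dihydroxylated (OsO4 cat., NMO) to cis-cyclohex-4-ene-1,2-diol F2, ketalised (2,2-dimethoxypropane, TsOH) to acetonide F3, brominated (Br2, CH2Cl2, −78 °C) to the trans-dibromide F4, and dehydrobrominated twice (DBU, toluene, reflux) to the meso diene acetonide F5.
- Photooxygenation (O2, tetraphenylporphyrin, light) anti to the ketal gives the meso endoperoxide F6. An asymmetric Kornblum–DeLaMare rearrangement with a cinchona-alkaloid base removes one of the two enantiotopic bridgehead hydrogens and should give hydroxy enone F7 with C3, C4 and C5 in place.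
- F7 is acetylated (Ac2O, pyridine) to F8, hydroxymethylated (aq. HCHO, imidazole, NaHCO3) to F9, and benzoylated at O7 (BzCl, pyridine) to F10. Aqueous trifluoroacetic acid removes the ketal to give diol F11.
- The α-ketol hydroxyl O5 of F11 (more acidic, next to the flat carbonyl carbon) is benzoylated selectively (BzCl 1 equiv, 2,4,6-collidine, −40 °C) to give 10.

The price is catalyst-controlled rather than enzyme-controlled enantioselectivity and a late site-selective acylation.

**Step 2.** Site selectivity between the two cis hydroxyls may be poor, the silyl group may migrate between them, or the mono-protected diene may aromatise on handling. The fallback gives up early differentiation, sets out from 2 and comes back at 10. Diol 2 is ketalised (2,2-dimethoxypropane, TsOH, 0 °C) to the bromodiene acetonide F12. Photooxygenation gives the bromo endoperoxide F13 and thiourea the hydroxy enone F7, which is carried through F8, F9, F10 and F11 to 10 as described for step 1. The ketal also removes any concern about acid-labile groups in step 4.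

**Step 6.** The aqueous base may enolise the ketone toward C5 (epimerisation or acyl shift), hydrolyse an ester, or start β-elimination toward a phenol. The fallback forms the C1–C7 bond by cross-coupling instead of an aldol-type addition, sets out from 7 and comes back at 8. α-Iodination (I2, pyridine, CH2Cl2, 0 °C) gives the iodo enone F14, and Stille coupling with (tributylstannyl)methanol (Pd(PPh3)4, CuI, dioxane, 70 °C) under neutral conditions gives 8.

**Step 9.** Hydride may be delivered without direction from the less hindered face (C6 epimer), conjugate reduction may expel the C7 benzoate, or the O5 benzoate may migrate to O4 or O6. The fallback sets C6 by inversion instead of delivery, sets out from 9 and comes back at 11.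
- Luche reduction of 9 (NaBH4, CeCl3·7H2O, MeOH, −78 °C) with the silyl ether still in place is expected to give alcohol F15, with O6 cis to O5, by attack anti to the substituents on C4 and C5.
- Mitsunobu inversion with chloroacetic acid (PPh3, DIAD, toluene, 0 °C) gives chloroacetate F16.
- Thiourea (with 2,6-lutidine, EtOH) removes the chloroacetyl group selectively to give alcohol F17, and HF·pyridine removes the silyl ether to give 11.

If the Luche reduction instead gives F17 directly, only the desilylation remains.

## Further compounds

F1 | step 1 | cyclohexa-1,4-diene | C1=CCC=CC1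
F2 | step 1 | cis-cyclohex-4-ene-1,2-diol (meso) | O[C@H]1CC=CC[C@H]1O
F3 | step 1 | cis-2,2-dimethyl-3a,4,7,7a-tetrahydro-1,3-benzodioxole (meso) | CC1(C)O[C@H]2CC=CC[C@H]2O1
F4 | step 1 | trans-5,6-dibromo-cis-2,2-dimethylhexahydro-1,3-benzodioxole (racemic, one enantiomer drawn) | CC1(C)O[C@H]2C[C@@H](Br)[C@H](Br)C[C@H]2O1
F5 | step 1 | cis-2,2-dimethyl-3a,7a-dihydro-1,3-benzodioxole (meso) | CC1(C)O[C@H]2C=CC=C[C@H]2O1
F6 | step 1 | meso endoperoxide of F5 (2,3-dioxabicyclo[2.2.2]oct-5-ene with the 7,8-O-isopropylidene group anti to the peroxide bridge) | CC1(C)O[C@H]2[C@H]3C=C[C@H](OO3)[C@H]2O1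
F7 | step 1 | (3aS,4R,7aS)-4-hydroxy-2,2-dimethyl-3a,4-dihydro-1,3-benzodioxol-7(7aH)-one | CC1(C)O[C@H]2[C@H](O)C=CC(=O)[C@H]2O1
F8 | step 1 | (3aS,4R,7aS)-2,2-dimethyl-7-oxo-3a,4,7,7a-tetrahydro-1,3-benzodioxol-4-yl acetate | CC1(C)O[C@H]2[C@H](OC(C)=O)C=CC(=O)[C@H]2O1
F9 | step 1 | (3aS,4R,7aS)-6-(hydroxymethyl)-2,2-dimethyl-7-oxo-3a,4,7,7a-tetrahydro-1,3-benzodioxol-4-yl acetate | CC1(C)O[C@H]2[C@H](OC(C)=O)C=C(CO)C(=O)[C@H]2O1
F10 | step 1 | [(3aS,4R,7aS)-4-(acetyloxy)-2,2-dimethyl-7-oxo-3a,4,7,7a-tetrahydro-1,3-benzodioxol-6-yl]methyl benzoate | CC1(C)O[C@H]2[C@H](OC(C)=O)C=C(COC(=O)c3ccccc3)C(=O)[C@H]2O1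
F11 | step 1 | [(3R,4R,5S)-3-(acetyloxy)-4,5-dihydroxy-6-oxocyclohex-1-en-1-yl]methyl benzoate | O[C@H]1[C@H](OC(C)=O)C=C(COC(=O)c2ccccc2)C(=O)[C@H]1O
F12 | step 2 | (3aS,7aS)-4-bromo-2,2-dimethyl-3a,7a-dihydro-1,3-benzodioxole | CC1(C)O[C@H]2C=CC=C(Br)[C@H]2O1
F13 | step 2 | bromo endoperoxide of F12 (1-bromo-2,3-dioxabicyclo[2.2.2]oct-5-ene with the 7,8-O-isopropylidene group anti to the peroxide bridge) | CC1(C)O[C@H]2[C@H]3C=C[C@](Br)(OO3)[C@H]2O1
F14 | step 6 | (1S,5R,6S)-5-(acetyloxy)-6-[(tert-butyldimethylsilyl)oxy]-3-iodo-2-oxocyclohex-3-en-1-yl benzoate | CC(C)(C)[Si](C)(C)O[C@H]1[C@H](OC(C)=O)C=C(I)C(=O)[C@H]1OC(=O)c1ccccc1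
F15 | step 9 | [(3R,4S,5R,6R)-3-(acetyloxy)-5-(benzoyloxy)-4-[(tert-butyldimethylsilyl)oxy]-6-hydroxycyclohex-1-en-1-yl]methyl benzoate | CC(C)(C)[Si](C)(C)O[C@H]1[C@H](OC(C)=O)C=C(COC(=O)c2ccccc2)[C@@H](O)[C@H]1OC(=O)c1ccccc1
F16 | step 9 | [(3R,4S,5R,6S)-3-(acetyloxy)-5-(benzoyloxy)-4-[(tert-butyldimethylsilyl)oxy]-6-[(chloroacetyl)oxy]cyclohex-1-en-1-yl]methyl benzoate | CC(C)(C)[Si](C)(C)O[C@H]1[C@H](OC(C)=O)C=C(COC(=O)c2ccccc2)[C@H](OC(=O)CCl)[C@H]1OC(=O)c1ccccc1
F17 | step 9 | [(3R,4S,5R,6S)-3-(acetyloxy)-5-(benzoyloxy)-4-[(tert-butyldimethylsilyl)oxy]-6-hydroxycyclohex-1-en-1-yl]methyl benzoate | CC(C)(C)[Si](C)(C)O[C@H]1[C@H](OC(C)=O)C=C(COC(=O)c2ccccc2)[C@H](O)[C@H]1OC(=O)c1ccccc1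
A1 | alternative 1 | D-galactose (open-chain form) | O=C[C@H](O)[C@@H](O)[C@@H](O)[C@H](O)CO
A2 | alternative 1 | galacto-configured 2-[(benzoyloxy)methyl]-3,6-bis-O-(tert-butyldimethylsilyl)-4,5-O-isopropylideneocta-1,7-diene-3,4,5,6-tetrol | C=C[C@@H](O[Si](C)(C)C(C)(C)C)[C@@H]1OC(C)(C)O[C@@H]1[C@@H](O[Si](C)(C)C(C)(C)C)C(=C)COC(=O)c1ccccc1
A3 | alternative 2 | (−)-shikimic acid, (3R,4S,5R)-3,4,5-trihydroxycyclohex-1-ene-1-carboxylic acid | OC(=O)C1=C[C@@H](O)[C@@H](O)[C@H](O)C1
A4 | alternative 2 | methyl 4-epi-shikimate, methyl (3R,4R,5R)-3,4,5-trihydroxycyclohex-1-ene-1-carboxylate | COC(=O)C1=C[C@@H](O)[C@H](O)[C@H](O)C1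
A5 | alternative 3 | (1Z,3E)-1,4-bis(acetyloxy)-2-[(benzoyloxy)methyl]buta-1,3-diene (both acetoxy groups outside) | CC(=O)O/C=C/C(COC(=O)c1ccccc1)=C/OC(C)=O
A6 | alternative 3 | vinylene carbonate (1,3-dioxol-2-one) | O=C1OC=CO1
A7 | alternative 3 | exo cycloadduct: 3,6-di-O-acetyl-7-O-benzoyl-4,5-O-carbonyl derivative of the tetrol core (racemic, enantiomer matching 11 drawn) | O=C1O[C@H]2[C@H](OC(C)=O)C=C(COC(=O)c3ccccc3)[C@H](OC(C)=O)[C@H]2O1
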